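The constants are hidden, so the one of substrate + partner has to be read from the earlier runs.

| setting | ash | larch | north | south-east |
|---|---|---|---|---|
| substrate | 0.20 M (in portions, 3) | 0.20 M (in portions, 3) | 0.20 M (in portions, 3) | 0.20 M |
| partner | 0.10 M | 0.15 M | 0.200 M | 0.200 M |
| remark | run made earlier; portions every 2.0 h | run made earlier; portions every 2.0 h | the portions of substrate follow each other after 2.0 h, the first at the start | everything together at the start |
| time |  |  | 8.0 h | 8.0 h |

| run | time / h | single product / % |
|---|---|---|
| ash | 0.667 | 7.5 |
| ash | 1.00 | 10.3 |
| ash | 1.33 | 12.8 |
| ash | 2.50 | 18.1 |
| ash | 3.00 | 22.5 |
| ash | 5.00 | 27.7 |
| ash | 8.00 | 31.1 |
| larch | 0.417 | 7.7 |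
| larch | 1.33 | 13.2 |
| larch | 2.50 | 20.0 |
| larch | 3.00 | 24.7 |
| larch | 5.00 | 30.2 |
| larch | 6.00 | 32.6 |
| larch | 8.00 | 33.5 |

(scatter of a reading: 1 percentage point)

* the winner by amount of single product, in percent of the substrate charged; "neither" if no more than 2 percentage points parts them (north / south-east / neither)
* how much single product is there at the end, in percent of the substrate charged: north
* how much single product is there at the end, in percent of the substrate charged: south-east

- what may be going on: partner + bis adduct -> triple product; substrate + partner -> single product; partner + triple product -> tetra adduct; partner + single product -> bis adduct

Two times are held against each other here: the life of substrate under partner, and the interval between portions. At 0.417 h in the larch run, 23.1% of the first portion stands as single product. Taking partner as charged, substrate decaying exponentially and none of that single product used further, this reads as a rough rate constant of 4.20 /M/h. At north's starting partner, substrate then has a reckoned life of 1.19 h. That gives 1.68 for the dosing number, the interval divided by that life.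

The two ends are simple. At a small dosing number, portions pile up unreacted and dosing resembles charging at once. At a large one, with partner still in excess (pseudo-first-order), each portion reacts away within the interval, and its single product then meets partner with little fresh substrate beside it. In north the interval is longer than the reckoned life, and with partner held as charged 18.6% of the first portion is reckoned to remain when the second arrives. On that comparison this reckoning favours south-east, though it gives no yield.

The forecast also chose south-east, with 35% for north and 40% for south-east: “keeps substrate high relative to single product”.

North ends at 33.2% and south-east at 46.2%, so south-east wins, 6.2 percentage points above the forecast's south-east figure.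

    partner + bis adduct → triple product (k = 0.650 /M/h)
    substrate + partner → single product (k = 5.90 /M/h)
    partner + triple product → tetra adduct (k = 9.90 /M/h)
    partner + single product → bis adduct (k = 3.60 /M/h)

Just before north's last portion, partner stands at 21.6% of its charge. On that partner the dosing number is 0.362, and north ends with 36.7% of its substrate unreacted.

A neighbour of north, dosed alike but charged with 0.80 M of partner, has a dosing number of 6.72 with partner taken as charged, which points to portions consumed within the interval and single product used up further. That neighbour ends with 0.0899% substrate, 2.15% single product and 56.0% tetra adduct.

Readings and results were generated by integration with constants of no real substance, noise included.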